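**Retrosynthetic overview**
1. The last bond is the C8 angelate ester. The furanone ring comes from a gold-catalysed closure of a macrocyclic α′-hydroxy ynone.
2. The ten-membered carbocycle is closed at C3–C4 by an intramolecular Sonogashira coupling of a (Z)-alkenyl iodide with an alkyne.
3. Key union: a spirolactone half (as a nitrile oxide) and an enynol half are joined by a magnesium-alkoxide-directed (3+2) cycloaddition that forms C8–C9 and C10–O. The isoxazoline is a masked β-hydroxy ketone, and C8–OH is set by a 1,3-anti reduction.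
4. The spirocyclohexene comes from two enolate alkylations of a cis-lactone acid followed by ring-closing metathesis. The cis-lactone comes from an Evans anti-aldol of a succinyl imide with (Z)-3-iodobut-2-enal.
5. Ring order: γ-lactone, spirocyclohexene, isoxazoline (temporary), ten-membered ring, furanone.

Assumption: the SMILES is read as (4Z,6S,7R,8R,10R,11S) with a cis-fused γ-lactone and the homoprenyl group on the ring carbon 1,3 to the spiro centre; this isomer is made.
Assumption: locants in late names are C1 furanone C=O, C2 furanone CH, C3 enol-ether carbon, C4(=C5) bearing methyl C15, C6 lactone O–CH, C7, C8 oxygenated CH, C9 CH2, C10 quaternary carbon bearing methyl C14, C11 spiro carbon, C12 lactone C=O.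
Assumption: the auxiliary, Alpine-Borane, the silylhydroxylamine, catalysts and bulk reagents are named in the Conditions and carry no compound number.

**Route**

Step 1
Reactants: 1 succinic anhydride
Product: 2 4-methoxy-4-oxobutanoic acid
Conditions: MeOH, reflux
Reagents that add atoms: methanol, CO
Why: Alcoholysis of a cyclic anhydride gives the half ester cleanly.

Step 2
Reactants: 2 4-methoxy-4-oxobutanoic acid
Product: 4 (4R)-4-benzyl-3-(4-methoxy-4-oxobutanoyl)-1,3-oxazolidin-2-one, via mixed pivalic anhydride 3 (not isolated)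
Conditions: t-BuCOCl, Et3N, THF, −20 °C; then (4R)-4-benzyl-1,3-oxazolidin-2-one, LiCl, −20 °C → rt
Reagents that add atoms: (4R)-4-benzyl-1,3-oxazolidin-2-one, O=C1N[C@H](Cc2ccccc2)CO1
Why: Mixed-anhydride N-acylation activates the acid at the unhindered carbonyl and LiCl makes the oxazolidinone nucleophilic enough without strong base.

Step 3
Reactants: 5 but-2-yn-1-ol
Product: 7 (2Z)-3-iodobut-2-en-1-ol, via cyclic alkenylalanate 6 (not isolated)
Conditions: NaAlH2(OCH2CH2OMe)2, Et2O, 0 °C → rt; then I2, THF, −78 → 0 °C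
Reagents that add atoms: iodine, II
Why: Hydroxyl-directed trans-hydroalumination places aluminium on C3 in a five-membered alanate, and iodinolysis with retention gives only the Z iodide.

Step 4
Reactants: 7 (2Z)-3-iodobut-2-en-1-ol
Product: 8 (2Z)-3-iodobut-2-enal
Conditions: MnO2, CH2Cl2, rt
Reagents that add atoms: none
Why: MnO2 oxidises the allylic alcohol under neutral conditions that do not isomerise the Z double bond.

Step 5
Reactants: 4 (4R)-4-benzyl-3-(4-methoxy-4-oxobutanoyl)-1,3-oxazolidin-2-one; 8 (2Z)-3-iodobut-2-enal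
Product: 11 (4R)-4-benzyl-3-{[(2R,3S)-2-[(1Z)-2-iodoprop-1-en-1-yl]-5-oxooxolan-3-yl]carbonyl}-1,3-oxazolidin-2-one, via aldol silyl ether 9 (not isolated), via hydroxy ester 10 (not isolated)
Conditions: MgCl2 (20 mol %), Et3N, Me3SiCl, EtOAc, rt; then MeOH, CF3CO2H (cat.); then TsOH·H2O (cat.), CH2Cl2, rt
Reagents that add atoms: none
Why: In the Evans magnesium-halide-catalysed anti-aldol the chelated Z-enolate of the (R)-benzyl imide is attacked by the enal on the face away from the benzyl group through a boat-like transition state, which sets C6 and C7 anti; acid desilylation and lactonisation then give the cis-β,γ-disubstituted lactone.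

Step 6
Reactants: 11 the lactone imide
Product: 13 (2R,3S)-2-[(1Z)-2-iodoprop-1-en-1-yl]-5-oxooxolane-3-carboxylic acid, via peroxy acid 12 (not isolated)
Conditions: LiOH, H2O2, THF/H2O, 0 °C; then Na2SO3; then HCl to pH 2
Reagents that add atoms: hydrogen peroxide, OO
Why: Lithium hydroperoxide cleaves the exocyclic imide carbonyl selectively without touching C7, and any opened lactone recloses on acidification because only the five-membered ring can form.

Step 7
Reactants: 14 but-3-en-1-ol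
Product: 15 but-3-en-1-yl trifluoromethanesulfonate
Conditions: Tf2O, 2,6-lutidine, CH2Cl2, −78 °C, used at once
Reagents that add atoms: trifluoromethanesulfonic anhydride, O=S(=O)(OS(=O)(=O)C(F)(F)F)C(F)(F)F
Why: O-Sulfonylation gives a primary electrophile reactive enough to alkylate an enolate at −78 °C, where elimination to butadiene is slow.

Step 8
Reactants: 13 the lactone acid; 15 but-3-en-1-yl trifluoromethanesulfonate
Product: 17 (2R,3S,4S)-4-(but-3-en-1-yl)-2-[(1Z)-2-iodoprop-1-en-1-yl]-5-oxooxolane-3-carboxylic acid (major C4 epimer), via dilithium dianion 16 (not isolated)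
Conditions: LiN(SiMe3)2 (2.1 equiv), THF, −78 °C; then 15 (1.05 equiv), −78 → −40 °C; then 1 M HCl
Reagents that add atoms: none
Why: In the carboxylate–enolate dianion the lactone enolate carbon is the most basic site and is C-alkylated, while the carboxylate keeps C7 from being deprotonated; the new C11 centre is re-enolised in step 11, so its ratio does not matter.

Step 9
Reactants: 18 2-methylprop-2-en-1-ol; 19 1-bromo-3-methylbut-2-ene
Product: 21 6-methyl-2-methylidenehept-5-en-1-ol, via dilithio alkoxide 20 (not isolated)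
Conditions: n-BuLi (2.2 equiv), TMEDA, Et2O/hexane, 0 °C → rt; then 19, −78 °C → rt; then H2O
Reagents that add atoms: none
Why: Allylic metalation of the lithium alkoxide gives a dianion that is alkylated at carbon by the primary allylic bromide (SN2).

Step 10
Reactants: 21 6-methyl-2-methylidenehept-5-en-1-ol
Product: 22 2-(bromomethyl)-6-methylhepta-1,5-diene
Conditions: CBr4, PPh3, CH2Cl2, 0 °C
Reagents that add atoms: carbon tetrabromide, BrC(Br)(Br)Br
Why: The Appel reaction converts the allylic alcohol to the bromide under neutral conditions; direct and allylic substitution give the same product.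

Step 11
Reactants: 17 the butenyl lactone acid; 22 2-(bromomethyl)-6-methylhepta-1,5-diene
Product: 24 (2R,3S,4S)-4-(but-3-en-1-yl)-2-[(1Z)-2-iodoprop-1-en-1-yl]-4-(6-methyl-2-methylidenehept-5-en-1-yl)-5-oxooxolane-3-carboxylic acid, via dilithium dianion 23 (not isolated)
Conditions: LiN(SiMe3)2 (2.2 equiv), THF/DMPU, −78 °C; then 22, −78 → −20 °C; then 1 M HCl
Reagents that add atoms: none
Why: The planar enolate is alkylated on the face away from the cis-disposed C6 and C7 substituents, so the allylic group enters trans to the C7 carboxylate and fixes the quaternary C11 centre.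

Step 12
Reactants: 24 the dialkylated lactone acid
Product: 25 (3R,4S,5S)-3-[(1Z)-2-iodoprop-1-en-1-yl]-7-(4-methylpent-3-en-1-yl)-1-oxo-2-oxaspiro[4.5]dec-7-ene-4-carboxylic acid
Conditions: second-generation Grubbs catalyst (H2IMes)(PCy3)Cl2Ru=CHPh (5 mol %), CH2Cl2 (5 mM), 40 °C
Reagents that add atoms: none
Why: Ring-closing metathesis joins the monosubstituted butenyl alkene to the 1,1-disubstituted alkene to give the six-membered ring with the side chain 1,3 to the spiro carbon, and the trisubstituted prenyl and iodoalkene units are inert; no stereocentre changes.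

Step 13
Reactants: 25 the spirolactone acid
Product: 26 (3R,4S,5S)-N-[(tert-butyldiphenylsilyl)oxy]-3-[(1Z)-2-iodoprop-1-en-1-yl]-7-(4-methylpent-3-en-1-yl)-1-oxo-2-oxaspiro[4.5]dec-7-ene-4-carboxamide
Conditions: TBDPSONH2, DCC, HOBt (cat.), CH2Cl2, 0 °C → rt
Reagents that add atoms: O-(tert-butyldiphenylsilyl)hydroxylamine, NO[Si](c1ccccc1)(c1ccccc1)C(C)(C)C
Why: Carbodiimide amidation gives the O-silyl hydroxamate, a nitrile oxide precursor at the acid oxidation level that avoids a β-acyloxy aldehyde.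

Step 14
Reactants: 27 ethynyl(trimethyl)silane; 28 2-methylprop-2-enal
Product: 30 rac-2-methyl-5-(trimethylsilyl)pent-1-en-4-yn-3-ol, via lithium acetylide 29 (not isolated)
Conditions: n-BuLi, THF, −78 °C; then 28, −78 → 0 °C; then H2O
Reagents that add atoms: none
Why: The lithium acetylide adds 1,2 to the enal.

Step 15
Reactants: 30 rac-2-methyl-5-(trimethylsilyl)pent-1-en-4-yn-3-ol
Product: 31 2-methyl-5-(trimethylsilyl)pent-1-en-4-yn-3-one
Conditions: MnO2, CH2Cl2, rt, used at once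
Reagents that add atoms: none
Why: The doubly activated (allylic and propargylic) alcohol is oxidised by MnO2 under neutral conditions.

Step 16
Reactants: 31 2-methyl-5-(trimethylsilyl)pent-1-en-4-yn-3-one
Product: 33 (3S)-2-methyl-5-(trimethylsilyl)pent-1-en-4-yn-3-ol, via borinate ester 32 (not isolated)
Conditions: (S)-Alpine-Borane (from (−)-α-pinene, 1.5 equiv), THF, rt, 3 d; then ethanolamine
Reagents that add atoms: none
Why: In the Midland reduction the linear alkynyl group is the small substituent in the boat transition state, so the (S)-reagent gives the (S)-carbinol, by analogy with (R)-reagent giving (R)-1-octyn-3-ol.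

Step 17
Reactants: 26 the O-silyl hydroxamate; 33 (3S)-2-methyl-5-(trimethylsilyl)pent-1-en-4-yn-3-ol
Product: 36 (3R,4R,5S)-4-{(5R)-5-[(1R)-1-hydroxy-3-(trimethylsilyl)prop-2-yn-1-yl]-5-methyl-4,5-dihydro-1,2-oxazol-3-yl}-3-[(1Z)-2-iodoprop-1-en-1-yl]-7-(4-methylpent-3-en-1-yl)-2-oxaspiro[4.5]dec-7-en-1-one, via nitrile oxide 34 (not isolated), via magnesium alkoxide 35 (not isolated)
Conditions: Tf2O, Et3N, CH2Cl2, −40 °C; then added to 33 (2.5 equiv)/EtMgBr (2.4 equiv), CH2Cl2, −40 → 0 °C; then H2O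
Reagents that add atoms: none
Why: Dehydration of the O-silyl hydroxamate gives the nitrile oxide, and in the Kanemasa magnesium-alkoxide-directed (3+2) cycloaddition the chelated dipole is delivered to the allylic alkene with oxygen at the substituted carbon and syn to the carbinol oxygen (hydrogen inside, alkynyl anti), which sets C10 as R; the silylated alkyne and the trisubstituted alkenes are much slower dipolarophiles.

Step 18
Reactants: 36 the isoxazoline alcohol
Product: 37 the C1 triethylsilyl ether of 36, (3R,4R,5S)-3-[(1Z)-2-iodoprop-1-en-1-yl]-4-{(5R)-5-methyl-5-[(1R)-1-(triethylsilyloxy)-3-(trimethylsilyl)prop-2-yn-1-yl]-4,5-dihydro-1,2-oxazol-3-yl}-7-(4-methylpent-3-en-1-yl)-2-oxaspiro[4.5]dec-7-en-1-one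
Conditions: Et3SiCl, imidazole, DMAP (cat.), CH2Cl2, 0 °C
Reagents that add atoms: chlorotriethylsilane, CC[Si](Cl)(CC)CC
Why: Silylation of the only free hydroxyl stops the C1 oxygen from binding boron in step 20 and makes the C1 substituent the large, non-coordinating group at C10.

Step 19
Reactants: 37 the silylated isoxazoline
Product: 39 (3R,4S,5S)-4-[(3R,4R)-3-hydroxy-3-methyl-4-(triethylsilyloxy)-6-(trimethylsilyl)hex-5-ynoyl]-3-[(1Z)-2-iodoprop-1-en-1-yl]-7-(4-methylpent-3-en-1-yl)-2-oxaspiro[4.5]dec-7-en-1-one, via hydroxy imine 38 (not isolated)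
Conditions: Mo(CO)6, MeCN/H2O (15:1), 80 °C
Reagents that add atoms: water, O
Why: Reductive N–O cleavage by Mo(CO)6 and hydrolysis of the imine unmask the β-hydroxy ketone (the isoxazoline acting as an aldol surrogate) under neutral conditions that leave C7 and the β-acyloxy ketone intact.

Step 20
Reactants: 39 the β-hydroxy ketone
Product: 40 (3R,4R,5S)-4-[(1R,3R,4R)-1,3-dihydroxy-3-methyl-4-(triethylsilyloxy)-6-(trimethylsilyl)hex-5-yn-1-yl]-3-[(1Z)-2-iodoprop-1-en-1-yl]-7-(4-methylpent-3-en-1-yl)-2-oxaspiro[4.5]dec-7-en-1-one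
Conditions: Me4NBH(OAc)3, MeCN/AcOH (1:1), −30 °C
Reagents that add atoms: none
Why: In the Evans–Saksena reduction the C10 alkoxy-acetoxyborohydride delivers hydride intramolecularly through a chair with the bulky C1 substituent equatorial, giving the 1,3-anti diol and so C8 as R.

Step 21
Reactants: 40 the anti diol
Product: 42 macrocyclic enyne triol (1R,4Z,6S,7R,8R,10R,11S), the ten-membered C1–C10 ring with hydroxyls at C1, C8 and C10 and the C2≡C3–C4(CH3)=C5 enyne, fused to the spirolactone, via terminal alkyne 41 (not isolated)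
Conditions: Bu4NF/AcOH (1:1), THF, 0 °C → rt; then syringe pump into Pd(PPh3)4 (10 mol %), CuI (20 mol %), Et3N, THF (1 mM), 40 °C
Reagents that add atoms: none
Why: Buffered fluoride removes both silyl groups, and an intramolecular Sonogashira coupling closes the ten-membered ring at C3–C4 with retention of the Z geometry; the Z-alkene and the cis-lactone hold the two ends close together.

Step 22
Reactants: 42 the macrocyclic enyne triol
Product: 44 8-hydroxy furanone (4Z,6S,7R,8R,10R,11S), the target lacking its angeloyl group, via macrocyclic ynone 43 (not isolated)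
Conditions: MnO2, CH2Cl2, rt; filter; then (Ph3P)AuCl/AgOTf (5 mol %), toluene, rt
Reagents that add atoms: none
Why: MnO2 oxidises only the propargylic C1 alcohol, and gold-activated 5-endo-dig addition of the C10 hydroxyl to C3 of the ynone forms the furan-3(2H)-one across the ring; the C8 hydroxyl cannot compete because it would form a seven-membered ring.

Step 23
Reactants: 44 the 8-hydroxy furanone; 45 angelic acid [(2Z)-2-methylbut-2-enoic acid]
Product: 47 the target, (4Z,6S,7R,8R,10R,11S)-8-angelate, via mixed anhydride 46 (not isolated)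
Conditions: 45, 2,4,6-trichlorobenzoyl chloride, Et3N, toluene, rt; then 44, toluene, 75 °C
Reagents that add atoms: none
Why: Yamaguchi-type mixed-anhydride acylation without a nucleophilic catalyst esterifies the single free secondary alcohol with retention at C8 and without isomerising the angelate to the tiglate.

**Compound list**

1 | succinic anhydride | O=C1CCC(=O)O1 | starting material
2 | 4-methoxy-4-oxobutanoic acid | COC(=O)CCC(=O)O | intermediate
3 | 4-methoxy-4-oxobutanoic pivalic anhydride (not isolated) | COC(=O)CCC(=O)OC(=O)C(C)(C)C | intermediate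
4 | (4R)-4-benzyl-3-(4-methoxy-4-oxobutanoyl)-1,3-oxazolidin-2-one | COC(=O)CCC(=O)N1[C@H](Cc2ccccc2)COC1=O | intermediate
5 | but-2-yn-1-ol | CC#CCO | starting material
6 | sodium cyclic alkenylalanate, five-membered C=C–C–O–Al ring with two 2-methoxyethoxy groups on aluminium (not isolated) | CC1=CCO[Al-]1(OCCOC)OCCOC.[Na+] | intermediate
7 | (2Z)-3-iodobut-2-en-1-ol | C/C(I)=C/CO | intermediate
8 | (2Z)-3-iodobut-2-enal | C/C(I)=C/C=O | intermediate
9 | methyl (3S,4R,5Z)-3-{[(4R)-4-benzyl-2-oxo-1,3-oxazolidin-3-yl]carbonyl}-6-iodo-4-(trimethylsilyloxy)hept-5-enoate (not isolated) | COC(=O)C[C@@H]([C@@H](O[Si](C)(C)C)/C=C(/C)I)C(=O)N1[C@H](Cc2ccccc2)COC1=O | intermediate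
10 | methyl (3S,4R,5Z)-3-{[(4R)-4-benzyl-2-oxo-1,3-oxazolidin-3-yl]carbonyl}-4-hydroxy-6-iodohept-5-enoate (not isolated) | COC(=O)C[C@@H]([C@@H](O)/C=C(/C)I)C(=O)N1[C@H](Cc2ccccc2)COC1=O | intermediate
11 | (4R)-4-benzyl-3-{[(2R,3S)-2-[(1Z)-2-iodoprop-1-en-1-yl]-5-oxooxolan-3-yl]carbonyl}-1,3-oxazolidin-2-one (cis lactone) | I/C(C)=C\[C@@H]1OC(=O)C[C@@H]1C(=O)N2[C@H](Cc3ccccc3)COC2=O | intermediate
12 | (2R,3S)-2-[(1Z)-2-iodoprop-1-en-1-yl]-5-oxooxolane-3-carboperoxoic acid (not isolated) | I/C(C)=C\[C@@H]1OC(=O)C[C@@H]1C(=O)OO | intermediate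
13 | (2R,3S)-2-[(1Z)-2-iodoprop-1-en-1-yl]-5-oxooxolane-3-carboxylic acid | I/C(C)=C\[C@@H]1OC(=O)C[C@@H]1C(=O)O | intermediate
14 | but-3-en-1-ol | C=CCCO | starting material
15 | but-3-en-1-yl trifluoromethanesulfonate | C=CCCOS(=O)(=O)C(F)(F)F | intermediate
16 | dilithium carboxylate–lactone enolate of 13 (not isolated) | I/C(C)=C\[C@@H]1OC([O-])=C[C@@H]1C(=O)[O-].[Li+].[Li+] | intermediate
17 | (2R,3S,4S)-4-(but-3-en-1-yl)-2-[(1Z)-2-iodoprop-1-en-1-yl]-5-oxooxolane-3-carboxylic acid (major C4 epimer) | I/C(C)=C\[C@@H]1OC(=O)[C@@H](CCC=C)[C@@H]1C(=O)O | intermediate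
18 | 2-methylprop-2-en-1-ol | C=C(C)CO | starting material
19 | 1-bromo-3-methylbut-2-ene | CC(C)=CCBr | starting material
20 | dilithium 2-(oxidomethyl)prop-2-en-1-ide (not isolated) | [Li+].[Li+].[CH2-]C(=C)C[O-] | intermediate
21 | 6-methyl-2-methylidenehept-5-en-1-ol | C=C(CO)CCC=C(C)C | intermediate
22 | 2-(bromomethyl)-6-methylhepta-1,5-diene | C=C(CBr)CCC=C(C)C | intermediate
23 | dilithium carboxylate–lactone enolate of 17 (not isolated) | I/C(C)=C\[C@@H]1OC([O-])=C(CCC=C)[C@@H]1C(=O)[O-].[Li+].[Li+] | intermediate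
24 | (2R,3S,4S)-4-(but-3-en-1-yl)-2-[(1Z)-2-iodoprop-1-en-1-yl]-4-(6-methyl-2-methylidenehept-5-en-1-yl)-5-oxooxolane-3-carboxylic acid | I/C(C)=C\[C@@H]1OC(=O)[C@](CC(=C)CCC=C(C)C)(CCC=C)[C@@H]1C(=O)O | intermediate
25 | (3R,4S,5S)-3-[(1Z)-2-iodoprop-1-en-1-yl]-7-(4-methylpent-3-en-1-yl)-1-oxo-2-oxaspiro[4.5]dec-7-ene-4-carboxylic acid | I/C(C)=C\[C@@H]1OC(=O)[C@]2(CCC=C(CCC=C(C)C)C2)[C@@H]1C(=O)O | intermediate
26 | (3R,4S,5S)-N-[(tert-butyldiphenylsilyl)oxy]-3-[(1Z)-2-iodoprop-1-en-1-yl]-7-(4-methylpent-3-en-1-yl)-1-oxo-2-oxaspiro[4.5]dec-7-ene-4-carboxamide | I/C(C)=C\[C@@H]1OC(=O)[C@]2(CCC=C(CCC=C(C)C)C2)[C@@H]1C(=O)NO[Si](c3ccccc3)(c4ccccc4)C(C)(C)C | intermediate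
27 | ethynyl(trimethyl)silane | C#C[Si](C)(C)C | starting material
28 | 2-methylprop-2-enal | C=C(C)C=O | starting material
29 | lithium (trimethylsilyl)acetylide (not isolated) | [Li+].[C-]#C[Si](C)(C)C | intermediate
30 | rac-2-methyl-5-(trimethylsilyl)pent-1-en-4-yn-3-ol | C=C(C)C(O)C#C[Si](C)(C)C | intermediate
31 | 2-methyl-5-(trimethylsilyl)pent-1-en-4-yn-3-one | C=C(C)C(=O)C#C[Si](C)(C)C | intermediate
32 | 9-{[(3S)-2-methyl-5-(trimethylsilyl)pent-1-en-4-yn-3-yl]oxy}-9-borabicyclo[3.3.1]nonane (not isolated) | C=C(C)[C@H](OB1C2CCCC1CCC2)C#C[Si](C)(C)C | intermediate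
33 | (3S)-2-methyl-5-(trimethylsilyl)pent-1-en-4-yn-3-ol | C=C(C)[C@H](O)C#C[Si](C)(C)C | intermediate
34 | (3R,4R,5S)-3-[(1Z)-2-iodoprop-1-en-1-yl]-7-(4-methylpent-3-en-1-yl)-1-oxo-2-oxaspiro[4.5]dec-7-ene-4-carbonitrile N-oxide (not isolated) | I/C(C)=C\[C@@H]1OC(=O)[C@]2(CCC=C(CCC=C(C)C)C2)[C@@H]1C#[N+][O-] | intermediate
35 | bromomagnesium (3S)-2-methyl-5-(trimethylsilyl)pent-1-en-4-yn-3-olate (not isolated) | C=C(C)[C@H](O[Mg]Br)C#C[Si](C)(C)C | intermediate
36 | (3R,4R,5S)-4-{(5R)-5-[(1R)-1-hydroxy-3-(trimethylsilyl)prop-2-yn-1-yl]-5-methyl-4,5-dihydro-1,2-oxazol-3-yl}-3-[(1Z)-2-iodoprop-1-en-1-yl]-7-(4-methylpent-3-en-1-yl)-2-oxaspiro[4.5]dec-7-en-1-one | I/C(C)=C\[C@@H]1OC(=O)[C@]2(CCC=C(CCC=C(C)C)C2)[C@@H]1C3=NO[C@](C)(C3)[C@H](O)C#C[Si](C)(C)C | intermediate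
37 | (3R,4R,5S)-3-[(1Z)-2-iodoprop-1-en-1-yl]-4-{(5R)-5-methyl-5-[(1R)-1-(triethylsilyloxy)-3-(trimethylsilyl)prop-2-yn-1-yl]-4,5-dihydro-1,2-oxazol-3-yl}-7-(4-methylpent-3-en-1-yl)-2-oxaspiro[4.5]dec-7-en-1-one | I/C(C)=C\[C@@H]1OC(=O)[C@]2(CCC=C(CCC=C(C)C)C2)[C@@H]1C3=NO[C@](C)(C3)[C@H](O[Si](CC)(CC)CC)C#C[Si](C)(C)C | intermediate
38 | β-hydroxy imine, the C8=NH analogue of 39 (not isolated) | I/C(C)=C\[C@@H]1OC(=O)[C@]2(CCC=C(CCC=C(C)C)C2)[C@@H]1C(=N)C[C@@](C)(O)[C@H](O[Si](CC)(CC)CC)C#C[Si](C)(C)C | intermediate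
39 | (3R,4S,5S)-4-[(3R,4R)-3-hydroxy-3-methyl-4-(triethylsilyloxy)-6-(trimethylsilyl)hex-5-ynoyl]-3-[(1Z)-2-iodoprop-1-en-1-yl]-7-(4-methylpent-3-en-1-yl)-2-oxaspiro[4.5]dec-7-en-1-one | I/C(C)=C\[C@@H]1OC(=O)[C@]2(CCC=C(CCC=C(C)C)C2)[C@@H]1C(=O)C[C@@](C)(O)[C@H](O[Si](CC)(CC)CC)C#C[Si](C)(C)C | intermediate
40 | (3R,4R,5S)-4-[(1R,3R,4R)-1,3-dihydroxy-3-methyl-4-(triethylsilyloxy)-6-(trimethylsilyl)hex-5-yn-1-yl]-3-[(1Z)-2-iodoprop-1-en-1-yl]-7-(4-methylpent-3-en-1-yl)-2-oxaspiro[4.5]dec-7-en-1-one | I/C(C)=C\[C@@H]1OC(=O)[C@]2(CCC=C(CCC=C(C)C)C2)[C@@H]1[C@H](O)C[C@@](C)(O)[C@H](O[Si](CC)(CC)CC)C#C[Si](C)(C)C | intermediate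
41 | (3R,4R,5S)-3-[(1Z)-2-iodoprop-1-en-1-yl]-7-(4-methylpent-3-en-1-yl)-4-[(1R,3R,4R)-1,3,4-trihydroxy-3-methylhex-5-yn-1-yl]-2-oxaspiro[4.5]dec-7-en-1-one (not isolated) | I/C(C)=C\[C@@H]1OC(=O)[C@]2(CCC=C(CCC=C(C)C)C2)[C@@H]1[C@H](O)C[C@@](C)(O)[C@H](O)C#C | intermediate
42 | macrocyclic enyne triol (1R,4Z,6S,7R,8R,10R,11S): ten-membered C1–C10 ring, OH at C1, C8, C10, C2≡C3, C4(CH3)=C5, cis-fused C6/C7 spirolactone | O[C@@H]1C[C@@](C)(O)[C@H](O)C#C/C(C)=C\[C@@H]2OC(=O)[C@]3(CCC=C(CCC=C(C)C)C3)[C@@H]21 | intermediate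
43 | macrocyclic α′-hydroxy ynone (4Z,6S,7R,8R,10R,11S): as 42 with C1=O (not isolated) | O[C@@H]1C[C@@](C)(O)C(=O)C#C/C(C)=C\[C@@H]2OC(=O)[C@]3(CCC=C(CCC=C(C)C)C3)[C@@H]21 | intermediate
44 | 8-hydroxy furanone (4Z,6S,7R,8R,10R,11S): the target without the angeloyl group | O[C@@H]1C[C@@]2(C)OC(=CC2=O)/C(C)=C\[C@@H]2OC(=O)[C@]3(CCC=C(CCC=C(C)C)C3)[C@@H]21 | intermediate
45 | angelic acid, (2Z)-2-methylbut-2-enoic acid | C/C=C(/C)C(=O)O | starting material
46 | (2Z)-2-methylbut-2-enoic 2,4,6-trichlorobenzoic anhydride (not isolated) | C/C=C(/C)C(=O)OC(=O)c1c(Cl)cc(Cl)cc1Cl | intermediate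
47 | CNP0226905.2, (4Z,6S,7R,8R,10R,11S)-8-[(2Z)-2-methylbut-2-enoyloxy] spiro furanone lactone | C/C=C(/C)C(=O)O[C@@H]1C[C@@]2(C)OC(=CC2=O)/C(C)=C\[C@@H]2OC(=O)[C@]3(CCC=C(CCC=C(C)C)C3)[C@@H]21 | target

**Step count**

Total step count: 23.
Longest linear sequence: 15 steps (1, 2, 5, 6, 8, 11, 12, 13, 17, 18, 19, 20, 21, 22, 23).

**Steps most likely to fail**

Step 21 (closing a strained ten-membered enyne ring by Sonogashira coupling on an unprotected triol). The fallback sets out from 40 and returns at 44. Desilylation with Bu4NF/AcOH is stopped at triol 41, which is isolated. MnO2 then oxidises the propargylic alcohol to the terminal α′-hydroxy ynone (3R,4R,5S)-4-[(1R,3R)-1,3-dihydroxy-3-methyl-4-oxohex-5-yn-1-yl]-3-[(1Z)-2-iodoprop-1-en-1-yl]-7-(4-methylpent-3-en-1-yl)-2-oxaspiro[4.5]dec-7-en-1-one F1. (Ph3P)AuCl/AgOTf closes it to the open-chain furanone (3R,4R,5S)-4-{(1R)-1-hydroxy-2-[(2R)-2-methyl-3-oxo-2,3-dihydrofuran-2-yl]ethyl}-3-[(1Z)-2-iodoprop-1-en-1-yl]-7-(4-methylpent-3-en-1-yl)-2-oxaspiro[4.5]dec-7-en-1-one F2, whose C3 is still unsubstituted. An intramolecular Heck reaction (Pd(OAc)2, P(o-tolyl)3, Ag2CO3, MeCN, 1 mM, 70 °C) then forms the C3–C4 bond: the alkenylpalladium adds to the enol-ether terminus C3, and β-hydride elimination through the palladium enolate restores the furanone and gives 44. The ring is thus closed on the finished, less strained furanone instead of on the alkyne.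

Step 17 (intermolecular directed cycloaddition in the presence of nearby alkenes; dimerisation or internal trapping of the nitrile oxide).

Step 5 (a succinate half-ester imide and a β-iodo enal are outside the tested range of the magnesium-catalysed anti-aldol). The fallback sets out from 2 and 8 and returns at 13. Acid 2 is acylated as in step 2 onto the enantiomeric auxiliary to give (4S)-4-benzyl-3-(4-methoxy-4-oxobutanoyl)-1,3-oxazolidin-2-one F3. Its Z-boron enolate (Bu2BOTf, i-Pr2NEt, CH2Cl2, −78 °C) adds to 8 in the Evans syn sense to give methyl (3S,4S,5Z)-3-{[(4S)-4-benzyl-2-oxo-1,3-oxazolidin-3-yl]carbonyl}-4-hydroxy-6-iodohept-5-enoate F4, which has the required C7 and the opposite C6. Acid work-up closes it to the trans lactone imide (4S)-4-benzyl-3-{[(2S,3S)-2-[(1Z)-2-iodoprop-1-en-1-yl]-5-oxooxolan-3-yl]carbonyl}-1,3-oxazolidin-2-one F5, and LiOH/H2O2 gives the trans acid (2S,3S)-2-[(1Z)-2-iodoprop-1-en-1-yl]-5-oxooxolane-3-carboxylic acid F6. LiOH opens the lactone to the hydroxy diacid (2S)-2-[(1S,2Z)-1-hydroxy-3-iodobut-2-en-1-yl]butanedioic acid F7, kept cold and never strongly acidified. Mitsunobu lactonisation (PPh3, DIAD, THF, 0 °C) closes the five-membered ring with inversion at C6 and gives the cis acid 13.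

**Further compounds**

F1 | step 21 | (3R,4R,5S)-4-[(1R,3R)-1,3-dihydroxy-3-methyl-4-oxohex-5-yn-1-yl]-3-[(1Z)-2-iodoprop-1-en-1-yl]-7-(4-methylpent-3-en-1-yl)-2-oxaspiro[4.5]dec-7-en-1-one | I/C(C)=C\[C@@H]1OC(=O)[C@]2(CCC=C(CCC=C(C)C)C2)[C@@H]1[C@H](O)C[C@@](C)(O)C(=O)C#C
F2 | step 21 | (3R,4R,5S)-4-{(1R)-1-hydroxy-2-[(2R)-2-methyl-3-oxo-2,3-dihydrofuran-2-yl]ethyl}-3-[(1Z)-2-iodoprop-1-en-1-yl]-7-(4-methylpent-3-en-1-yl)-2-oxaspiro[4.5]dec-7-en-1-one | I/C(C)=C\[C@@H]1OC(=O)[C@]2(CCC=C(CCC=C(C)C)C2)[C@@H]1[C@H](O)C[C@@]3(C)OC=CC3=O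
F3 | step 5 | (4S)-4-benzyl-3-(4-methoxy-4-oxobutanoyl)-1,3-oxazolidin-2-one | COC(=O)CCC(=O)N1[C@@H](Cc2ccccc2)COC1=O
F4 | step 5 | methyl (3S,4S,5Z)-3-{[(4S)-4-benzyl-2-oxo-1,3-oxazolidin-3-yl]carbonyl}-4-hydroxy-6-iodohept-5-enoate | COC(=O)C[C@@H]([C@H](O)/C=C(/C)I)C(=O)N1[C@@H](Cc2ccccc2)COC1=O
F5 | step 5 | (4S)-4-benzyl-3-{[(2S,3S)-2-[(1Z)-2-iodoprop-1-en-1-yl]-5-oxooxolan-3-yl]carbonyl}-1,3-oxazolidin-2-one | I/C(C)=C\[C@H]1OC(=O)C[C@@H]1C(=O)N2[C@@H](Cc3ccccc3)COC2=O
F6 | step 5 | (2S,3S)-2-[(1Z)-2-iodoprop-1-en-1-yl]-5-oxooxolane-3-carboxylic acid | I/C(C)=C\[C@H]1OC(=O)C[C@@H]1C(=O)O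
F7 | step 5 | (2S)-2-[(1S,2Z)-1-hydroxy-3-iodobut-2-en-1-yl]butanedioic acid | OC(=O)C[C@@H]([C@H](O)/C=C(/C)I)C(=O)O
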